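**Route overview**

1. Chain numbering used throughout: C1 = CO2H carbon, C2 = quaternary C(CH3)(CO2H), C3 and C7 = ring-fusion CH, C4(Et)=C5 = cyclopentene alkene, C6 = CH(CH3), C8(Et)=C9 = cyclohexene alkene, C10 = quaternary C(Et)(styryl), C11=C12–Ph = styryl.
2. Enabling feature: the six-membered ring C7–C8=C9–C10–C2–C3 has the pattern of a [4+2] adduct (alkene C8=C9 flanked by the σ-bonds C2–C10 and C3–C7). Because C3 and C7 are also the ends of the bridge C4=C5–C6, breaking those two bonds opens the cyclohexene and the cyclopentene together to one open-chain (2E,4Z,6R,7E,9E,11E)-pentaenoic acid.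
3. Cuts, in retrosynthetic order: C2–C10 with C3–C7 (intramolecular Diels–Alder); C8–C9 (Suzuki–Miyaura union of a C1–C8 iodotrienoic acid and a C9–C12 dienyl boronate); then C2=C3 (Wittig), C4=C5 (Still–Gennari) and C7=C8 (alkyne hydrozirconation–iodination) in the west, C11=C12 (Horner–Wadsworth–Emmons) and C9–C10 (iodoform–malonate) in the east.
4. Forward order: both fragments are built as open chains, the chain is joined at C8–C9 in the second-to-last step, and the two rings arise together in the final cycloaddition; no ring exists earlier.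
5. Stereochemistry: C6 comes from the (S)-Roche ester; alkene geometries come from Still–Gennari olefination (4Z), stabilised Wittig olefination (2E), syn-hydrozirconation (7E), decarboxylative elimination of the iodoform–malonate adduct (9E) and Horner–Wadsworth–Emmons olefination (11E); the cycloaddition, steered by C6, turns these geometries into C2, C3, C7 and C10.

Key step: step 21

Remark 1: the spatial arrangement at C6 is the same in every compound from the Roche ester to the target; its CIP label alternates between S and R only because the ranking of its neighbours changes.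
Remark 2: the pentaenoic acid is assumed to survive a cold, rapid work-up; any portion that has already cyclised is carried into the last step with it.
Remark 3: alkoxides, carboxylates and aluminium or boron ate complexes that are merely protonated or hydrolysed on work-up are treated as the work-up form of the product and are not numbered.

**Western fragment (C1–C8)**

Step 1
Reactants: 1 methyl (2S)-3-hydroxy-2-methylpropanoate ((S)-Roche ester)
Product: 2 methyl (2S)-3-[(tert-butyldimethylsilyl)oxy]-2-methylpropanoate
Conditions: TBSCl, imidazole, CH2Cl2, 0 °C → rt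
Reagents that add atoms: tert-butyldimethylsilyl chloride (TBSCl), CC(C)(C)[Si](C)(C)Cl
Why: Imidazole-mediated silylation of the primary alcohol is chemoselective and does not touch the stereocentre α to the ester.

Step 2
Reactants: 2 methyl (2S)-3-[(tert-butyldimethylsilyl)oxy]-2-methylpropanoate
Product: 3 (2S)-3-[(tert-butyldimethylsilyl)oxy]-2-methylpropanal
Conditions: i-Bu2AlH (1.1 equiv), CH2Cl2, −78 °C; MeOH quench, aq. KNaC4H4O6 (Rochelle salt) work-up
Reagents that add atoms: none
Why: Partial reduction of the methyl ester with i-Bu2AlH at −78 °C should stop at the aluminium hemiacetal, which releases the aldehyde only on work-up, so the α-stereocentre is never exposed to base (the ester carbon becomes C7, the silyloxymethyl carbon is C5).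

Step 3
Reactants: 3 (2S)-3-[(tert-butyldimethylsilyl)oxy]-2-methylpropanal
Product: 4 tert-butyl{[(2R)-4,4-dibromo-2-methylbut-3-en-1-yl]oxy}dimethylsilane
Conditions: CBr4, PPh3, Zn, CH2Cl2, rt (ylide formation); then 3, 0 °C
Reagents that add atoms: carbon tetrabromide, BrC(Br)(Br)Br
Why: Corey–Fuchs dibromo-olefination with the preformed ylide under neutral, zinc-mediated conditions should convert the aldehyde into the dibromoalkene without epimerising the adjacent stereocentre.

Step 4
Reactants: 4 tert-butyl{[(2R)-4,4-dibromo-2-methylbut-3-en-1-yl]oxy}dimethylsilane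
Product: 6 tert-butyldimethyl{[(2R)-2-methylhex-3-yn-1-yl]oxy}silane, via lithium acetylide 5 (not isolated)
Conditions: n-BuLi (2.1 equiv), THF, −78 °C; then EtI (5 equiv), DMPU, −78 °C → rt
Reagents that add atoms: iodoethane (EtI), CCI
Why: In the second stage of the Corey–Fuchs sequence, bromine–lithium exchange and Fritsch–Buttenberg–Wiechell-type rearrangement give the alkyne, a second equivalent of n-BuLi forms the acetylide, and SN2 alkylation with excess EtI in the presence of DMPU should outrun alkylation by the n-BuBr formed alongside.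

Step 5
Reactants: 6 tert-butyldimethyl{[(2R)-2-methylhex-3-yn-1-yl]oxy}silane
Product: 8 tert-butyl{[(2R,3E)-4-iodo-2-methylhex-3-en-1-yl]oxy}dimethylsilane, via alkenylzirconocene chloride 7 (not isolated)
Conditions: Cp2Zr(H)Cl (2.5 equiv), THF, 50 °C, dark; then I2, THF, 0 °C
Reagents that add atoms: iodine, II
Why: Syn-hydrozirconation of the internal alkyne with excess Cp2Zr(H)Cl under equilibrating conditions should move zirconium to C8, the carbon remote from the branched C6, and iodinolysis of the C–Zr bond with retention then gives the 7E iodide (H and I cis, C6 and ethyl cis).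

Step 6
Reactants: 8 tert-butyl{[(2R,3E)-4-iodo-2-methylhex-3-en-1-yl]oxy}dimethylsilane
Product: 9 (2R,3E)-4-iodo-2-methylhex-3-en-1-ol
Conditions: Bu4NF, THF, 0 °C → rt
Reagents that add atoms: none
Why: Fluoride-mediated desilylation of the primary silyl ether is compatible with the alkenyl iodide and leaves the allylic stereocentre alone.

Step 7
Reactants: 9 (2R,3E)-4-iodo-2-methylhex-3-en-1-ol
Product: 10 (2R,3E)-4-iodo-2-methylhex-3-enal
Conditions: Dess–Martin periodinane, NaHCO3, CH2Cl2, 0 °C; cold filtration, used at once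
Reagents that add atoms: none
Why: Dess–Martin oxidation under bicarbonate buffering is fast and non-basic, which is needed because the aldehyde is α-chiral and β,γ-unsaturated and must be used cold and immediately.

Step 8
Reactants: 11 methyl 2-[bis(2,2,2-trifluoroethoxy)phosphoryl]acetate
Product: 13 methyl 2-[bis(2,2,2-trifluoroethoxy)phosphoryl]butanoate (racemic), via potassium phosphonoacetate carbanion 12 (not isolated)
Conditions: KOt-Bu (1.0 equiv), THF, 0 °C; then EtI, 0 → 40 °C
Reagents that add atoms: iodoethane (EtI), CCI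
Why: C-alkylation (SN2) of the stabilised phosphonoacetate carbanion with a primary iodide gives the α-ethyl Still–Gennari reagent whose carbons become C3, C4 and the C4 ethyl.

Step 9
Reactants: 10 (2R,3E)-4-iodo-2-methylhex-3-enal and 13 methyl 2-[bis(2,2,2-trifluoroethoxy)phosphoryl]butanoate
Product: 15 methyl (2Z,4S,5E)-2-ethyl-6-iodo-4-methylocta-2,5-dienoate, via potassium phosphonate carbanion 14 (not isolated)
Conditions: 13, KN(SiMe3)2, 18-crown-6, THF, −78 °C; then 10, −78 °C; aq. NH4Cl quench at −78 °C
Reagents that add atoms: none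
Why: In the Still–Gennari olefination the electron-poor bis(trifluoroethyl) phosphonate under dissociating conditions eliminates rapidly from the kinetic adduct and should give the Z-enoate (ester cis to C6), setting the 4Z alkene, while the low temperature and the weakly basic carbanion preserve C6.

Step 10
Reactants: 15 methyl (2Z,4S,5E)-2-ethyl-6-iodo-4-methylocta-2,5-dienoate
Product: 16 (2Z,4S,5E)-2-ethyl-6-iodo-4-methylocta-2,5-dien-1-ol
Conditions: i-Bu2AlH (2.2 equiv), CH2Cl2, −78 °C; aq. KNaC4H4O6 work-up
Reagents that add atoms: none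
Why: 1,2-Reduction of the conjugated ester with i-Bu2AlH gives the allylic alcohol without affecting the alkenyl iodide or the Z-alkene.

Step 11
Reactants: 16 (2Z,4S,5E)-2-ethyl-6-iodo-4-methylocta-2,5-dien-1-ol
Product: 17 (2Z,4S,5E)-2-ethyl-6-iodo-4-methylocta-2,5-dienal
Conditions: MnO2, CH2Cl2, rt, dark; filtered and used directly
Reagents that add atoms: none
Why: MnO2 oxidation of the allylic alcohol is neutral and heterogeneous, which should keep the Z geometry of the enal.

Step 12
Reactants: 17 (2Z,4S,5E)-2-ethyl-6-iodo-4-methylocta-2,5-dienal and 18 ethyl 2-(triphenyl-λ5-phosphanylidene)propanoate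
Product: 19 ethyl (2E,4Z,6S,7E)-4-ethyl-8-iodo-2,6-dimethyldeca-2,4,7-trienoate
Conditions: PhMe, 60 °C, dark
Reagents that add atoms: none
Why: Wittig olefination with the stabilised α-methyl ylide is E-selective and should set the 2E alkene, completing the (2E,4Z)-dienoate with C1, C2 and the C2 methyl.

Step 13
Reactants: 19 ethyl (2E,4Z,6S,7E)-4-ethyl-8-iodo-2,6-dimethyldeca-2,4,7-trienoate
Product: 20 (2E,4Z,6S,7E)-4-ethyl-8-iodo-2,6-dimethyldeca-2,4,7-trienoic acid
Conditions: LiOH·H2O, THF/MeOH/H2O, rt → 40 °C; then 1 M HCl to pH 3, 0 °C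
Reagents that add atoms: lithium hydroxide, [Li+].[OH-]
Why: Saponification is done at this stage because the acyclic dienoate is accessible to hydroxide, whereas the ester of the cycloadduct would sit between two quaternary carbons.

**Eastern fragment (C9–C12)**

Step 14
Reactants: 21 diethyl 2-ethylpropanedioate (diethyl ethylmalonate)
Product: 23 diethyl 2-(diiodomethyl)-2-ethylpropanedioate, via sodium malonate enolate 22 (not isolated)
Conditions: NaH, Et2O, reflux; then CHI3, reflux
Reagents that add atoms: iodoform, IC(I)I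
Why: Alkylation of the sodium malonate with iodoform installs the CHI2 group whose carbon becomes C9 and forms the C9–C10 bond.

Step 15
Reactants: 23 diethyl 2-(diiodomethyl)-2-ethylpropanedioate
Product: 25 (2E)-2-ethyl-3-iodoprop-2-enoic acid, via dipotassium diiodomethylmalonate 24 (not isolated)
Conditions: KOH, EtOH/H2O (3:1), reflux; then aq. HCl
Reagents that add atoms: potassium hydroxide, [K+].[OH-]
Why: Saponification followed by decarboxylative anti-elimination of iodide (a Grob-type fragmentation of the β-iodo carboxylate) should give the iodoacrylic acid with iodine cis to ethyl, the E isomer, which fixes the later 9E geometry.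

Step 16
Reactants: 25 (2E)-2-ethyl-3-iodoprop-2-enoic acid
Product: 26 (2E)-2-ethyl-3-iodoprop-2-en-1-ol
Conditions: LiAlH4, Et2O, 0 °C → rt; aq. KNaC4H4O6 work-up
Reagents that add atoms: none
Why: LiAlH4 reduction of a 2-alkyl-3-iodoacrylic acid to the allylic alcohol is a known transformation that spares the alkenyl iodide at low temperature.

Step 17
Reactants: 26 (2E)-2-ethyl-3-iodoprop-2-en-1-ol
Product: 27 (2E)-2-ethyl-3-iodoprop-2-enal
Conditions: MnO2, CH2Cl2, rt, dark; filtered solution used directly
Reagents that add atoms: none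
Why: MnO2 oxidation of the allylic alcohol gives the β-iodoenal without loss of geometry, and the volatile, light-sensitive aldehyde is carried on in solution.

Step 18
Reactants: 27 (2E)-2-ethyl-3-iodoprop-2-enal and 28 diethyl benzylphosphonate
Product: 30 [(1E,3E)-3-ethyl-4-iodobuta-1,3-dien-1-yl]benzene, via potassium benzylphosphonate carbanion 29 (not isolated)
Conditions: 28, KOt-Bu, THF, 0 °C; then 27, −78 → 0 °C, dark
Reagents that add atoms: none
Why: Horner–Wadsworth–Emmons olefination with the semistabilised benzylphosphonate anion is strongly E-selective and should set the 11E styryl alkene while adding C12 and the phenyl ring.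

Step 19
Reactants: 30 [(1E,3E)-3-ethyl-4-iodobuta-1,3-dien-1-yl]benzene
Product: 32 2-[(1E,3E)-2-ethyl-4-phenylbuta-1,3-dien-1-yl]-4,4,5,5-tetramethyl-1,3,2-dioxaborolane, via dienyllithium 31 (not isolated)
Conditions: t-BuLi (2.1 equiv), Et2O, −78 °C; then i-PrOBpin, −78 °C → rt; aq. NH4Cl
Reagents that add atoms: 2-isopropoxy-4,4,5,5-tetramethyl-1,3,2-dioxaborolane (i-PrOBpin), CC(C)OB1OC(C)(C)C(C)(C)O1
Why: Iodine–lithium exchange with two equivalents of t-BuLi at −78 °C is faster than addition to the diene and proceeds with retention, and borylation of the alkenyllithium with the isopropoxyboronate gives the pinacol boronate after loss of isopropoxide.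

**Union and cyclisation**

Step 20
Reactants: 20 (2E,4Z,6S,7E)-4-ethyl-8-iodo-2,6-dimethyldeca-2,4,7-trienoic acid and 32 2-[(1E,3E)-2-ethyl-4-phenylbuta-1,3-dien-1-yl]-4,4,5,5-tetramethyl-1,3,2-dioxaborolane
Product: 33 (2E,4Z,6R,7E,9E,11E)-4,8,10-triethyl-2,6-dimethyl-12-phenyldodeca-2,4,7,9,11-pentaenoic acid
Conditions: Pd(PPh3)4 (10 mol %), aq. K3PO4, THF, degassed, 35 °C, dark; then aq. NaH2PO4 (pH 4), 0 °C, rapid cold work-up
Reagents that add atoms: none
Why: Suzuki–Miyaura coupling (oxidative addition of the alkenyl iodide to zerovalent palladium, base-assisted transmetalation of the alkenyl boronate, reductive elimination) should form C8–C9 with retention at both alkenes, and the carboxylate is tolerated under aqueous phosphate conditions.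

Step 21
Reactants: 33 (2E,4Z,6R,7E,9E,11E)-4,8,10-triethyl-2,6-dimethyl-12-phenyldodeca-2,4,7,9,11-pentaenoic acid
Product: 34 (1S,3aS,4S,5R,7aR)-3,5,7-triethyl-1,4-dimethyl-5-[(E)-2-phenylethenyl]-3a,4,5,7a-tetrahydro-1H-indene-4-carboxylic acid (target CNP0242622.1)
Conditions: PhMe (0.01 M), BHT (trace), degassed, 70 °C, dark
Reagents that add atoms: none
Why: The step is a concerted, suprafacial thermal [4+2] cycloaddition of normal electron demand in which the alkyl- and styryl-substituted diene C7=C8–C9=C10 adds to the α-methylacrylic acid terminus C2=C3, so that C2–C10 and C3–C7 form in one event. The closest known reaction type is the type 1 intramolecular Diels–Alder reaction of (E)-nona-1,6,8-trienes carrying a carbonyl activator at the dienophile terminus, which gives trans-fused hydrindenes and is also known as a biomimetic cyclisation of polyene acids. The cyclohexene ring closes by the cycloaddition proper (four diene carbons plus two dienophile carbons), and the cyclopentene ring closes as the fused ring of the intramolecular mode, because the new C3–C7 bond joins the two ends of the three-atom tether C4=C5–C6, whose 4Z alkene becomes the endocyclic double bond. At C2 and C3 the 2E dienophile geometry puts the C2 methyl cis to C4, at C7 and C10 the 7E,9E diene geometry puts the styryl group cis to C6, the carboxyl-endo transition state with the tether anti relates the two pairs (trans ring fusion, CO2H cis to styryl), and the C6 stereocentre chooses the diene face and thereby the absolute configuration of all four new centres. The step needs carboxyl-endo selectivity and a single diene face: the first should be secured by the rigid Z-tether, which in the tether-endo alternative would have to push the C4 ethyl over the C8 ethyl of the diene, aided by secondary overlap of the carboxyl group, and the second by allylic 1,3-strain, which holds the C6 hydrogen in the plane of C7=C8 next to the C8 ethyl so that the tether delivers the dienophile to the face opposite the C6 methyl and that methyl ends up trans to C8 on the cyclopentene. Other cycloaddition modes should not compete, since C4=C5 is an unactivated dienophile for the C9–C12 diene and the dienoic acid cannot span C7=C8 through the one-atom link C6.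

**Compound list**

1 | methyl (2S)-3-hydroxy-2-methylpropanoate | COC(=O)[C@@H](C)CO | starting material
2 | methyl (2S)-3-[(tert-butyldimethylsilyl)oxy]-2-methylpropanoate | COC(=O)[C@@H](C)CO[Si](C)(C)C(C)(C)C | intermediate
3 | (2S)-3-[(tert-butyldimethylsilyl)oxy]-2-methylpropanal | O=C[C@@H](C)CO[Si](C)(C)C(C)(C)C | intermediate
4 | tert-butyl{[(2R)-4,4-dibromo-2-methylbut-3-en-1-yl]oxy}dimethylsilane | BrC(Br)=C[C@@H](C)CO[Si](C)(C)C(C)(C)C | intermediate
5 | [(3R)-4-{[tert-butyl(dimethyl)silyl]oxy}-3-methylbut-1-yn-1-yl]lithium | [Li]C#C[C@@H](C)CO[Si](C)(C)C(C)(C)C | intermediate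
6 | tert-butyldimethyl{[(2R)-2-methylhex-3-yn-1-yl]oxy}silane | CC(C)(C)[Si](C)(C)OC[C@H](C)C#CCC | intermediate
7 | chlorobis(cyclopentadienyl)[(3E,5R)-6-{[tert-butyl(dimethyl)silyl]oxy}-5-methylhex-3-en-3-yl]zirconium | CC(C)(C)[Si](C)(C)OC[C@H](C)/C=C(/[Zr](Cl)(C1C=CC=C1)C1C=CC=C1)CC | intermediate
8 | tert-butyl{[(2R,3E)-4-iodo-2-methylhex-3-en-1-yl]oxy}dimethylsilane | CC(C)(C)[Si](C)(C)OC[C@H](C)/C=C(/I)CC | intermediate
9 | (2R,3E)-4-iodo-2-methylhex-3-en-1-ol | OC[C@H](C)/C=C(/I)CC | intermediate
10 | (2R,3E)-4-iodo-2-methylhex-3-enal | O=C[C@H](C)/C=C(/I)CC | intermediate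
11 | methyl 2-[bis(2,2,2-trifluoroethoxy)phosphoryl]acetate | COC(=O)CP(=O)(OCC(F)(F)F)OCC(F)(F)F | starting material
12 | potassium 1-[bis(2,2,2-trifluoroethoxy)phosphoryl]-2-methoxy-2-oxoethan-1-ide | [K+].COC(=O)[CH-]P(=O)(OCC(F)(F)F)OCC(F)(F)F | intermediate
13 | methyl 2-[bis(2,2,2-trifluoroethoxy)phosphoryl]butanoate (racemic) | COC(=O)C(CC)P(=O)(OCC(F)(F)F)OCC(F)(F)F | intermediate
14 | potassium 1-[bis(2,2,2-trifluoroethoxy)phosphoryl]-1-(methoxycarbonyl)propan-1-ide | [K+].COC(=O)[C-](CC)P(=O)(OCC(F)(F)F)OCC(F)(F)F | intermediate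
15 | methyl (2Z,4S,5E)-2-ethyl-6-iodo-4-methylocta-2,5-dienoate | COC(=O)/C(CC)=C\[C@H](C)/C=C(/I)CC | intermediate
16 | (2Z,4S,5E)-2-ethyl-6-iodo-4-methylocta-2,5-dien-1-ol | OC/C(CC)=C\[C@H](C)/C=C(/I)CC | intermediate
17 | (2Z,4S,5E)-2-ethyl-6-iodo-4-methylocta-2,5-dienal | O=C/C(CC)=C\[C@H](C)/C=C(/I)CC | intermediate
18 | ethyl 2-(triphenyl-λ5-phosphanylidene)propanoate | CCOC(=O)C(C)=P(c1ccccc1)(c1ccccc1)c1ccccc1 | starting material
19 | ethyl (2E,4Z,6S,7E)-4-ethyl-8-iodo-2,6-dimethyldeca-2,4,7-trienoate | CCOC(=O)/C(C)=C/C(CC)=C\[C@H](C)/C=C(/I)CC | intermediate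
20 | (2E,4Z,6S,7E)-4-ethyl-8-iodo-2,6-dimethyldeca-2,4,7-trienoic acid | OC(=O)/C(C)=C/C(CC)=C\[C@H](C)/C=C(/I)CC | intermediate
21 | diethyl 2-ethylpropanedioate | CCOC(=O)C(CC)C(=O)OCC | starting material
22 | sodium 1,3-diethoxy-2-ethyl-1,3-dioxopropan-2-ide | [Na+].CCOC(=O)[C-](CC)C(=O)OCC | intermediate
23 | diethyl 2-(diiodomethyl)-2-ethylpropanedioate | CCOC(=O)C(CC)(C(I)I)C(=O)OCC | intermediate
24 | dipotassium 2-(diiodomethyl)-2-ethylpropanedioate | [K+].[K+].[O-]C(=O)C(CC)(C(I)I)C([O-])=O | intermediate
25 | (2E)-2-ethyl-3-iodoprop-2-enoic acid | OC(=O)/C(CC)=C/I | intermediate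
26 | (2E)-2-ethyl-3-iodoprop-2-en-1-ol | OC/C(CC)=C/I | intermediate
27 | (2E)-2-ethyl-3-iodoprop-2-enal | O=C/C(CC)=C/I | intermediate
28 | diethyl benzylphosphonate | CCOP(=O)(Cc1ccccc1)OCC | starting material
29 | potassium (diethoxyphosphoryl)(phenyl)methanide | [K+].CCOP(=O)([CH-]c1ccccc1)OCC | intermediate
30 | [(1E,3E)-3-ethyl-4-iodobuta-1,3-dien-1-yl]benzene | I/C=C(CC)/C=C/c1ccccc1 | intermediate
31 | [(1E,3E)-2-ethyl-4-phenylbuta-1,3-dien-1-yl]lithium | [Li]/C=C(CC)/C=C/c1ccccc1 | intermediate
32 | 2-[(1E,3E)-2-ethyl-4-phenylbuta-1,3-dien-1-yl]-4,4,5,5-tetramethyl-1,3,2-dioxaborolane | CC1(C)OB(OC1(C)C)/C=C(CC)/C=C/c2ccccc2 | intermediate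
33 | (2E,4Z,6R,7E,9E,11E)-4,8,10-triethyl-2,6-dimethyl-12-phenyldodeca-2,4,7,9,11-pentaenoic acid | OC(=O)/C(C)=C/C(CC)=C\[C@H](C)/C=C(CC)/C=C(CC)/C=C/c1ccccc1 | intermediate
34 | (1S,3aS,4S,5R,7aR)-3,5,7-triethyl-1,4-dimethyl-5-[(E)-2-phenylethenyl]-3a,4,5,7a-tetrahydro-1H-indene-4-carboxylic acid | CCC1=C[C@](/C=C/c2ccccc2)(CC)[C@@](C)(C(=O)O)[C@@H]2C(CC)=C[C@H](C)[C@@H]12 | target

**Step count**

Total step count: 21 steps.
Longest linear sequence: 14 steps (1 → 34 through steps 1–7, 9–13, 20 and 21).

**Steps most likely to fail**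

Step 21 (key cycloaddition). The free acid may need a temperature at which the carboxyl-endo and carboxyl-exo transition states are no longer well separated, which would give the cis-fused isomer. A [1,5]-hydrogen shift from C6 along the 4Z-dienoic acid may also compete and erase the only pre-existing stereocentre. The fallback changes the activation from a thermally reacting acid to a Lewis-acid-complexed aldehyde, which should cyclise far below room temperature with a stronger endo preference. It sets out from ester 19 and returns at target 34. Ester 19 is coupled with boronate 32 under the conditions of step 20 to give the ethyl pentaenoate F1. Reduction with i-Bu2AlH (CH2Cl2, −78 °C) gives the pentaenol F2, which cannot cyclise because its dienophile is unactivated. MnO2 oxidation gives the pentaenal F3, which is treated at once with Me2AlCl (CH2Cl2, −78 → −20 °C) to give the bicyclic aldehyde F4 by the same bond formations. Pinnick oxidation (NaClO2, NaH2PO4, 2-methylbut-2-ene, t-BuOH/H2O) of the neopentylic aldehyde then gives 34.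

Step 20 (fragment union). Transmetalation of the 2,2-disubstituted alkenyl boronate to the hindered alkenylpalladium iodide may be slower than protodeboronation, and the warm aqueous base may let the polyene isomerise or cyclise in an uncontrolled medium. The fallback is a base-free Stille union. It sets out from iodide 30 and returns at 33. Iodide 30 is lithiated as in step 19 and the dienyllithium 31 is quenched with Bu3SnCl to give the dienylstannane F5. F5 is joined to acid 20 with Pd2(dba)3, AsPh3 and CuI in NMP at room temperature, which should give 33 with retention at both alkenes.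

Step 5 (hydrozirconation–iodination). An ethyl group differentiates the two alkyne carbons less than a methyl group would, so zirconium may not settle completely on C8, and the regioisomeric alkenyl iodide would be hard to remove. The fallback gives up alkyne hydrometalation and fixes the two C8 substituents by the order of two palladium couplings on a 1,1-dibromoalkene, where the bromine trans to the substituent reacts first. It sets out from dibromoalkene 4 and returns at 33. Suzuki–Miyaura coupling of 4 with boronate 32 (Pd2(dba)3, P(2-furyl)3, aq. Cs2CO3, 1,4-dioxane) at the bromine trans to C6 gives the (Z)-bromotriene F6. Negishi coupling with Et2Zn and Pd(P(t-Bu)3)2 in THF replaces the remaining bromine with retention and gives the triene silyl ether F7, which already holds the 7E,9E,11E unit. F7 is then taken through the operations of steps 6, 7, 9, 10, 11 and 12: desilylation to the trienol F8, Dess–Martin oxidation to the trienal F9, Still–Gennari olefination with 13 (through 14) to the Z-enoate F10, reduction to the allylic alcohol F11, MnO2 oxidation to the Z-enal F12 and Wittig olefination with 18 to the ethyl pentaenoate F1. Saponification of F1 as in step 13 rejoins the route at 33.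

Further compounds
F1 | step 21 | ethyl (2E,4Z,6R,7E,9E,11E)-4,8,10-triethyl-2,6-dimethyl-12-phenyldodeca-2,4,7,9,11-pentaenoate | CCOC(=O)/C(C)=C/C(CC)=C\[C@H](C)/C=C(CC)/C=C(CC)/C=C/c1ccccc1
F2 | step 21 | (2E,4Z,6R,7E,9E,11E)-4,8,10-triethyl-2,6-dimethyl-12-phenyldodeca-2,4,7,9,11-pentaen-1-ol | OC/C(C)=C/C(CC)=C\[C@H](C)/C=C(CC)/C=C(CC)/C=C/c1ccccc1
F3 | step 21 | (2E,4Z,6R,7E,9E,11E)-4,8,10-triethyl-2,6-dimethyl-12-phenyldodeca-2,4,7,9,11-pentaenal | O=C/C(C)=C/C(CC)=C\[C@H](C)/C=C(CC)/C=C(CC)/C=C/c1ccccc1
F4 | step 21 | (1S,3aS,4S,5R,7aR)-3,5,7-triethyl-1,4-dimethyl-5-[(E)-2-phenylethenyl]-3a,4,5,7a-tetrahydro-1H-indene-4-carbaldehyde | CCC1=C[C@](/C=C/c2ccccc2)(CC)[C@@](C)(C=O)[C@@H]2C(CC)=C[C@H](C)[C@@H]12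
F5 | step 20 | tributyl[(1E,3E)-2-ethyl-4-phenylbuta-1,3-dien-1-yl]stannane | CCCC[Sn](CCCC)(CCCC)/C=C(CC)/C=C/c1ccccc1
F6 | step 5 | tert-butyl{[(2R,3Z,5E,7E)-4-bromo-6-ethyl-2-methyl-8-phenylocta-3,5,7-trien-1-yl]oxy}dimethylsilane | CC(C)(C)[Si](C)(C)OC[C@H](C)/C=C(Br)/C=C(CC)/C=C/c1ccccc1
F7 | step 5 | tert-butyl{[(2R,3E,5E,7E)-4,6-diethyl-2-methyl-8-phenylocta-3,5,7-trien-1-yl]oxy}dimethylsilane | CC(C)(C)[Si](C)(C)OC[C@H](C)/C=C(CC)/C=C(CC)/C=C/c1ccccc1
F8 | step 5 | (2R,3E,5E,7E)-4,6-diethyl-2-methyl-8-phenylocta-3,5,7-trien-1-ol | OC[C@H](C)/C=C(CC)/C=C(CC)/C=C/c1ccccc1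
F9 | step 5 | (2R,3E,5E,7E)-4,6-diethyl-2-methyl-8-phenylocta-3,5,7-trienal | O=C[C@H](C)/C=C(CC)/C=C(CC)/C=C/c1ccccc1
F10 | step 5 | methyl (2Z,4R,5E,7E,9E)-2,6,8-triethyl-4-methyl-10-phenyldeca-2,5,7,9-tetraenoate | COC(=O)/C(CC)=C\[C@H](C)/C=C(CC)/C=C(CC)/C=C/c1ccccc1
F11 | step 5 | (2Z,4R,5E,7E,9E)-2,6,8-triethyl-4-methyl-10-phenyldeca-2,5,7,9-tetraen-1-ol | OC/C(CC)=C\[C@H](C)/C=C(CC)/C=C(CC)/C=C/c1ccccc1
F12 | step 5 | (2Z,4R,5E,7E,9E)-2,6,8-triethyl-4-methyl-10-phenyldeca-2,5,7,9-tetraenal | O=C/C(CC)=C\[C@H](C)/C=C(CC)/C=C(CC)/C=C/c1ccccc1
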